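**Remark (assumption):** the target is read as robinetinidol-(4β→8)-epigallocatechin 3-O-gallate, upper unit (2R,3S,4R) (2,3-trans-3,4-cis), lower unit (2R,3R) (2,3-cis); (+)-(2R,3R)-dihydrorobinetin is taken as a commercially available chiral-pool material.

## Retrosynthetic overview

1. Ring C of the lower (epigallocatechin gallate) unit is closed last, by a hetero-Diels–Alder reaction of an o-quinone methide (O1=C8a–C4a=C4H2 on lower ring A) with a Z enol gallate (C2=C3, carrying ring B and the galloyl ester); this forms O1–C2 and C3–C4 with the 2,3-cis ester in place.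
2. Enabling feature: C4 of that ring is an unsubstituted benzylic CH2 on C4a, ortho to O1 on C8a of a phloroglucinol ring A, and C2/C3 are a cis benzylic-ether/ester pair, the retron of an o-quinone methide plus a Z β-acyloxystyrene; with C8 occupied by the upper unit, O1 is the only phenol that can become the ring oxygen.
3. Before that, the interflavan C4–C8 bond is made by boron-directed cis-arylation of the flavan-3,4-diol from (+)-dihydrorobinetin; the upper 3-OH is never protected and is used twice as a directing group.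
4. Ring order: upper rings A, C, B (chiral pool, intact) → lower ring A joined as an arylboronic acid → ring B and galloyl ring brought in together in the enol ester → lower ring C closed → global hydrogenolysis.

Key step: step 12

## Route

Step 1
Reactants: 1 (+)-dihydrorobinetin
Product: 2 (2R,3R)-7-benzyloxy-3-hydroxy-2-[3,4,5-tris(benzyloxy)phenyl]chroman-4-one
Conditions: BnBr, K2CO3, DMF, rt, Ar
Reagents that add atoms: benzyl bromide, BrCc1ccccc1
Why: Williamson ether synthesis in which K2CO3 ionises only the four phenols (the aliphatic 3-OH stays free), and the mild, oxygen-free conditions should keep the base-sensitive trans C2/C3 pair intact.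

Step 2
Reactants: 2 (2R,3R)-7-benzyloxy-3-hydroxy-2-[3,4,5-tris(benzyloxy)phenyl]chroman-4-one
Product: 3 (2R,3S,4R)-7-benzyloxy-2-[3,4,5-tris(benzyloxy)phenyl]chromane-3,4-diol
Conditions: NaBH4, THF/MeOH, 0 °C
Reagents that add atoms: none
Why: Borohydride reduction of the aryl ketone should give mainly the 3,4-trans (4R) diol, and the C4 configuration is immaterial because C4 is planarised in step 6.

Step 3
Reactants: 4 3,5-bis(benzyloxy)phenol
Product: 5 2-bromo-3,5-bis(benzyloxy)phenol
Conditions: NBS, iPr2NH (cat.), CH2Cl2, −20 → 0 °C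
Reagents that add atoms: N-bromosuccinimide, O=C1CCC(=O)N1Br
Why: Amine-mediated ortho-selective electrophilic bromination of a phenol; the two ortho positions are equivalent and one equivalent of NBS at low temperature should stop at the monobromide.

Step 4
Reactants: 5 2-bromo-3,5-bis(benzyloxy)phenol
Product: 6 1,5-bis(benzyloxy)-2-bromo-3-(methoxymethoxy)benzene
Conditions: MOMCl, iPr2NEt, CH2Cl2, 0 °C → rt
Reagents that add atoms: chloromethyl methyl ether, COCCl
Why: O-Alkylation of the phenol as its methoxymethyl ether, which survives butyllithium and is later removed without touching benzyl ethers.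

Step 5
Reactants: 6 1,5-bis(benzyloxy)-2-bromo-3-(methoxymethoxy)benzene
Product: 9 [2,4-bis(benzyloxy)-6-(methoxymethoxy)phenyl]boronic acid, via aryllithium 7 (not isolated), via dimethyl arylboronate 8 (not isolated)
Conditions: n-BuLi, THF, −78 °C; B(OMe)3, −78 → 0 °C; H2O
Reagents that add atoms: trimethyl borate, COB(OC)OC; water, O
Why: Bromine–lithium exchange at −78 °C outruns benzylic deprotonation of the benzyl ethers, the aryllithium is trapped by trimethyl borate, and neutral aqueous work-up avoids protodeboronation of the electron-rich boronic acid.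

Step 6
Reactants: 3 (2R,3S,4R)-7-benzyloxy-2-[3,4,5-tris(benzyloxy)phenyl]chromane-3,4-diol; 9 [2,4-bis(benzyloxy)-6-(methoxymethoxy)phenyl]boronic acid
Product: 11 (2R,3S,4R)-4-[2,4-bis(benzyloxy)-6-(methoxymethoxy)phenyl]-7-benzyloxy-2-[3,4,5-tris(benzyloxy)phenyl]chroman-3-ol, via cyclic 3,4-O-arylboronate 10 (not isolated)
Conditions: 4 Å MS, CH2Cl2, rt; then (CF3)2CHOH, −20 → 0 °C; H2O
Reagents that add atoms: none
Why: Proposed new method: diol and boronic acid form boronate 10; ionisation of the doubly activated benzylic C4–O bond (para-benzyloxy, ortho ring oxygen) in (CF3)2CHOH leaves a C4 cation whose boron, still held on the 3-oxygen, passes its electron-rich aryl group to C4 through a five-membered transition state, so the new bond is cis to the 3-OH (4β) and is made at the boron-bearing carbon next to the OMOM group; closest known reaction types are the Petasis borono-Mannich reaction, hydroxyl-directed cis-arylation of cyclic N-acyliminium ions by boronic acids, and intramolecular aglycon delivery.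

Step 7
Reactants: 11 (2R,3S,4R)-4-[2,4-bis(benzyloxy)-6-(methoxymethoxy)phenyl]-7-benzyloxy-2-[3,4,5-tris(benzyloxy)phenyl]chroman-3-ol
Product: 12 (2R,3S,4R)-4-[2,4-bis(benzyloxy)-6-hydroxyphenyl]-7-benzyloxy-2-[3,4,5-tris(benzyloxy)phenyl]chroman-3-ol
Conditions: HCl (0.5 M), MeOH/THF, rt
Reagents that add atoms: none
Why: Acid-catalysed acetal exchange removes the methoxymethyl group, while the benzyl ethers and the interflavan bond (stabilised against acid by the 5-deoxy upper ring A) should survive.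

Step 8
Reactants: 12 (2R,3S,4R)-4-[2,4-bis(benzyloxy)-6-hydroxyphenyl]-7-benzyloxy-2-[3,4,5-tris(benzyloxy)phenyl]chroman-3-ol
Product: 13 4,6-bis(benzyloxy)-3-{(2R,3S,4R)-7-benzyloxy-3-hydroxy-2-[3,4,5-tris(benzyloxy)phenyl]chroman-4-yl}-2-hydroxybenzaldehyde
Conditions: MgCl2, Et3N, (CH2O)n, THF, reflux
Reagents that add atoms: paraformaldehyde (as formaldehyde), C=O
Why: Casnati–Skattebøl ortho-formylation, in which the magnesium phenoxide directs formaldehyde to the only free ortho carbon (the future C4a) and the hydroxymethyl intermediate is oxidised in situ by a second formaldehyde, so the carbon para to the phenol stays untouched.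

Step 9
Reactants: 13 4,6-bis(benzyloxy)-3-{(2R,3S,4R)-7-benzyloxy-3-hydroxy-2-[3,4,5-tris(benzyloxy)phenyl]chroman-4-yl}-2-hydroxybenzaldehyde
Product: 14 3,5-bis(benzyloxy)-2-{(2R,3S,4R)-7-benzyloxy-3-hydroxy-2-[3,4,5-tris(benzyloxy)phenyl]chroman-4-yl}-6-(hydroxymethyl)phenol
Conditions: NaBH4, THF/MeOH, 0 °C; pH 7 buffer
Reagents that add atoms: none
Why: Borohydride reduction of the aldehyde at 0 °C should give the o-hydroxybenzyl alcohol, which is used without chromatography because it is the direct precursor of the quinone methide.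

Step 10
Reactants: 15 3,4,5-tris(benzyloxy)benzaldehyde
Product: 16 1,2,3-tris(benzyloxy)-5-ethynylbenzene
Conditions: dimethyl (1-diazo-2-oxopropyl)phosphonate, K2CO3, MeOH/THF, rt
Reagents that add atoms: dimethyl (1-diazo-2-oxopropyl)phosphonate, COP(=O)(OC)C(=[N+]=[N-])C(C)=O
Why: Seyferth–Gilbert homologation with the Ohira–Bestmann reagent converts the aldehyde into the terminal alkyne under mild base compatible with benzyl ethers.

Step 11
Reactants: 16 1,2,3-tris(benzyloxy)-5-ethynylbenzene; 17 3,4,5-tris(benzyloxy)benzoic acid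
Product: 18 (Z)-2-[3,4,5-tris(benzyloxy)phenyl]ethenyl 3,4,5-tris(benzyloxy)benzoate
Conditions: Ru(2-methylallyl)2(Ph2P(CH2)4PPh2) (2 mol %), toluene, 65 °C
Reagents that add atoms: none
Why: Ruthenium-catalysed anti-Markovnikov addition of a carboxylic acid to a terminal alkyne through a vinylidene intermediate, which for aryl alkynes with this catalyst type gives the Z enol ester.

Step 12
Reactants: 14 3,5-bis(benzyloxy)-2-{(2R,3S,4R)-7-benzyloxy-3-hydroxy-2-[3,4,5-tris(benzyloxy)phenyl]chroman-4-yl}-6-(hydroxymethyl)phenol; 18 (Z)-2-[3,4,5-tris(benzyloxy)phenyl]ethenyl 3,4,5-tris(benzyloxy)benzoate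
Product: 20 dodeca-O-benzyl robinetinidol-(4β→8)-epigallocatechin 3-O-gallate (upper 3-OH free), via o-quinone methide 19 (not isolated)
Conditions: 18 (3 equiv), 4 Å MS, toluene, 60–80 °C, slow addition of 14
Reagents that add atoms: none
Why: Proposed new method: on warming, 14 loses water to give o-quinone methide 19 (O1=C8a–C4a=C4H2), which should undergo an inverse-electron-demand oxa-[4+2] cycloaddition with Z enol ester 18; the closest known reaction type is the hetero-Diels–Alder flavan synthesis from o-quinone methides and styrenes, the new element being a β-acyloxystyrene as the 2π partner. Ring C is closed by intermolecular [4+2] cycloaddition, the C3–C4 bond leading and the O1–C2 bond following in one concerted, asynchronous event. The 2,3-cis relationship is dictated by the Z geometry of 18 (suprafacial addition); the absolute sense (2R,3R) is expected from substrate control, because the upper 3-OH hydrogen-bonds to the quinone methide oxygen, which activates the heterodiene and fixes the rotamer about the C4–C8 bond so that upper ring A covers one face, while 18 adds endo (aryl and acyloxy under the heterodiene, away from the bulky C8 substituent) to the open face. Three selectivities are needed: regiochemistry (O1 to the benzylic carbon) is secured by the trialkoxyaryl group being a better π-donor than the cross-conjugated aroyloxy group, which makes the acyloxy-bearing carbon the nucleophilic terminus; site selectivity (4→8, not 4→6) is secured by the protecting-group pattern, O1 being the only free phenol and its only free ortho carbon carrying the CH2OH; chemoselectivity over self-alkylation of the electron-rich arenes is secured by neutral, acid-free generation of 19 in the presence of excess 18.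

Step 13
Reactants: 20 dodeca-O-benzyl robinetinidol-(4β→8)-epigallocatechin 3-O-gallate (upper 3-OH free)
Product: 21 robinetinidol-(4β→8)-epigallocatechin 3-O-gallate (target)
Conditions: H2 (1 atm), Pd(OH)2/C, THF/MeOH, rt
Reagents that add atoms: none
Why: Hydrogenolysis of the twelve benzyl ethers under neutral conditions should leave the gallate ester, the benzylic ring C–O bonds and all five stereocentres untouched.

## Compound list

1 | (+)-dihydrorobinetin, (2R,3R)-3,7-dihydroxy-2-(3,4,5-trihydroxyphenyl)chroman-4-one | O=C1c2ccc(O)cc2O[C@H](c2cc(O)c(O)c(O)c2)[C@H]1O | starting material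
2 | (2R,3R)-7-benzyloxy-3-hydroxy-2-[3,4,5-tris(benzyloxy)phenyl]chroman-4-one | O=C1c2ccc(OCc3ccccc3)cc2O[C@H](c2cc(OCc3ccccc3)c(OCc3ccccc3)c(OCc3ccccc3)c2)[C@H]1O | intermediate
3 | (2R,3S,4R)-7-benzyloxy-2-[3,4,5-tris(benzyloxy)phenyl]chromane-3,4-diol (2,3-trans-3,4-trans) | O[C@@H]1c2ccc(OCc3ccccc3)cc2O[C@H](c2cc(OCc3ccccc3)c(OCc3ccccc3)c(OCc3ccccc3)c2)[C@H]1O | intermediate
4 | 3,5-bis(benzyloxy)phenol | Oc1cc(OCc2ccccc2)cc(OCc2ccccc2)c1 | starting material
5 | 2-bromo-3,5-bis(benzyloxy)phenol | Oc1cc(OCc2ccccc2)cc(OCc2ccccc2)c1Br | intermediate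
6 | 1,5-bis(benzyloxy)-2-bromo-3-(methoxymethoxy)benzene | COCOc1cc(OCc2ccccc2)cc(OCc2ccccc2)c1Br | intermediate
7 | [2,4-bis(benzyloxy)-6-(methoxymethoxy)phenyl]lithium | COCOc1cc(OCc2ccccc2)cc(OCc2ccccc2)c1[Li] | intermediate (not isolated)
8 | dimethyl [2,4-bis(benzyloxy)-6-(methoxymethoxy)phenyl]boronate | COCOc1cc(OCc2ccccc2)cc(OCc2ccccc2)c1B(OC)OC | intermediate (not isolated)
9 | [2,4-bis(benzyloxy)-6-(methoxymethoxy)phenyl]boronic acid | COCOc1cc(OCc2ccccc2)cc(OCc2ccccc2)c1B(O)O | intermediate
10 | cyclic 3,4-O-arylboronate (1,3,2-dioxaborolane) of diol 3 with boronic acid 9 | COCOc1cc(OCc2ccccc2)cc(OCc2ccccc2)c1B1O[C@@H]2c3ccc(OCc4ccccc4)cc3O[C@H](c3cc(OCc4ccccc4)c(OCc4ccccc4)c(OCc4ccccc4)c3)[C@H]2O1 | intermediate (not isolated)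
11 | (2R,3S,4R)-4-[2,4-bis(benzyloxy)-6-(methoxymethoxy)phenyl]-7-benzyloxy-2-[3,4,5-tris(benzyloxy)phenyl]chroman-3-ol (2,3-trans-3,4-cis) | COCOc1cc(OCc2ccccc2)cc(OCc2ccccc2)c1[C@H]1c2ccc(OCc3ccccc3)cc2O[C@H](c2cc(OCc3ccccc3)c(OCc3ccccc3)c(OCc3ccccc3)c2)[C@H]1O | intermediate
12 | (2R,3S,4R)-4-[2,4-bis(benzyloxy)-6-hydroxyphenyl]-7-benzyloxy-2-[3,4,5-tris(benzyloxy)phenyl]chroman-3-ol | Oc1cc(OCc2ccccc2)cc(OCc2ccccc2)c1[C@H]1c2ccc(OCc3ccccc3)cc2O[C@H](c2cc(OCc3ccccc3)c(OCc3ccccc3)c(OCc3ccccc3)c2)[C@H]1O | intermediate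
13 | 4,6-bis(benzyloxy)-3-{(2R,3S,4R)-7-benzyloxy-3-hydroxy-2-[3,4,5-tris(benzyloxy)phenyl]chroman-4-yl}-2-hydroxybenzaldehyde | O=Cc1c(OCc2ccccc2)cc(OCc2ccccc2)c([C@H]2c3ccc(OCc4ccccc4)cc3O[C@H](c3cc(OCc4ccccc4)c(OCc4ccccc4)c(OCc4ccccc4)c3)[C@H]2O)c1O | intermediate
14 | 3,5-bis(benzyloxy)-2-{(2R,3S,4R)-7-benzyloxy-3-hydroxy-2-[3,4,5-tris(benzyloxy)phenyl]chroman-4-yl}-6-(hydroxymethyl)phenol | OCc1c(OCc2ccccc2)cc(OCc2ccccc2)c([C@H]2c3ccc(OCc4ccccc4)cc3O[C@H](c3cc(OCc4ccccc4)c(OCc4ccccc4)c(OCc4ccccc4)c3)[C@H]2O)c1O | intermediate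
15 | 3,4,5-tris(benzyloxy)benzaldehyde | O=Cc1cc(OCc2ccccc2)c(OCc2ccccc2)c(OCc2ccccc2)c1 | starting material
16 | 1,2,3-tris(benzyloxy)-5-ethynylbenzene | C#Cc1cc(OCc2ccccc2)c(OCc2ccccc2)c(OCc2ccccc2)c1 | intermediate
17 | 3,4,5-tris(benzyloxy)benzoic acid | OC(=O)c1cc(OCc2ccccc2)c(OCc2ccccc2)c(OCc2ccccc2)c1 | starting material
18 | (Z)-2-[3,4,5-tris(benzyloxy)phenyl]ethenyl 3,4,5-tris(benzyloxy)benzoate | O=C(O/C=C\c1cc(OCc2ccccc2)c(OCc2ccccc2)c(OCc2ccccc2)c1)c1cc(OCc2ccccc2)c(OCc2ccccc2)c(OCc2ccccc2)c1 | intermediate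
19 | o-quinone methide: 3,5-bis(benzyloxy)-6-methylidene-2-{(2R,3S,4R)-7-benzyloxy-3-hydroxy-2-[3,4,5-tris(benzyloxy)phenyl]chroman-4-yl}cyclohexa-2,4-dien-1-one | C=C1C(OCc2ccccc2)=CC(OCc2ccccc2)=C([C@H]2c3ccc(OCc4ccccc4)cc3O[C@H](c3cc(OCc4ccccc4)c(OCc4ccccc4)c(OCc4ccccc4)c3)[C@H]2O)C1=O | intermediate (not isolated)
20 | dodeca-O-benzyl robinetinidol-(4β→8)-epigallocatechin 3-O-gallate (all twelve phenols as benzyl ethers, upper 3-OH free; upper 2R,3S,4R, lower 2R,3R) | O=C(O[C@@H]1Cc2c(OCc3ccccc3)cc(OCc3ccccc3)c([C@H]3c4ccc(OCc5ccccc5)cc4O[C@H](c4cc(OCc5ccccc5)c(OCc5ccccc5)c(OCc5ccccc5)c4)[C@H]3O)c2O[C@@H]1c1cc(OCc2ccccc2)c(OCc2ccccc2)c(OCc2ccccc2)c1)c1cc(OCc2ccccc2)c(OCc2ccccc2)c(OCc2ccccc2)c1 | intermediate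
21 | robinetinidol-(4β→8)-epigallocatechin 3-O-gallate (CNP0269431.2) | O=C(O[C@@H]1Cc2c(O)cc(O)c([C@H]3c4ccc(O)cc4O[C@H](c4cc(O)c(O)c(O)c4)[C@H]3O)c2O[C@@H]1c1cc(O)c(O)c(O)c1)c1cc(O)c(O)c(O)c1 | target

## Summary and risks

Total step count: 13. Longest linear sequence: 9 steps (4 → 5 → 6 → 9 → 11 → 12 → 13 → 14 → 20 → 21).

Steps most likely to fail:

1. Step 12 (Proposed new method). What may go wrong: the quinone methide may oligomerise or alkylate the electron-rich arenes faster than it is trapped, the cycloaddition may run with low facial selectivity, or it may run with reversed regiochemistry. Fallback (known chemistry; sets out from aldehyde 13 with 16 and 17, comes back at 21): alkyne 16 and acid 17 are joined by gold-catalysed oxidative acyloxylation (Ph3PAuNTf2, 8-methylquinoline N-oxide) to 2-oxo-2-[3,4,5-tris(benzyloxy)phenyl]ethyl 3,4,5-tris(benzyloxy)benzoate F1. F1 and 13 are condensed with dry HCl in EtOAc (aldol condensation and cyclodehydration, the classical flavylium synthesis), which closes the same ring at the anthocyanidin oxidation level as the 3-galloyloxyflavylium chloride F2 with unambiguous constitution. Hydrogenation of F2 over Pd(OH)2/C should saturate the pyrylium ring by syn addition (2,3-cis) and remove all benzyl groups, giving 21 together with its lower-unit (2S,3S) diastereomer F3, which is removed by preparative HPLC.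

2. Step 6 (Proposed new method). What may go wrong: protodeboronation of the electron-rich boronic acid followed by undirected intermolecular arylation, with loss of both the 4β and the ortho control.

3. Step 9. What may go wrong: over-reduction through quinone methide formation and hydride capture, or decomposition of the labile salicyl alcohol on isolation. Fallback (sets out from phenol 12, comes back at 14): boronic acid-templated ortho-hydroxymethylation (PhB(OH)2, (CH2O)n, EtCO2H cat., toluene, reflux with water removal) gives the stable, storable 2-phenyl-4H-1,3,2-benzodioxaborin F4 without any hydride reagent; transesterification with 2,2-dimethylpropane-1,3-diol (THF, rt) releases 14 immediately before the key step.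

Further compounds
F1 | step 12 | 2-oxo-2-[3,4,5-tris(benzyloxy)phenyl]ethyl 3,4,5-tris(benzyloxy)benzoate | O=C(OCC(=O)c1cc(OCc2ccccc2)c(OCc2ccccc2)c(OCc2ccccc2)c1)c1cc(OCc2ccccc2)c(OCc2ccccc2)c(OCc2ccccc2)c1
F2 | step 12 | 5,7-bis(benzyloxy)-8-{(2R,3S,4R)-7-benzyloxy-3-hydroxy-2-[3,4,5-tris(benzyloxy)phenyl]chroman-4-yl}-2-[3,4,5-tris(benzyloxy)phenyl]-3-[3,4,5-tris(benzyloxy)benzoyloxy]chromenylium chloride | O=C(Oc1cc2c(OCc3ccccc3)cc(OCc3ccccc3)c([C@H]3c4ccc(OCc5ccccc5)cc4O[C@H](c4cc(OCc5ccccc5)c(OCc5ccccc5)c(OCc5ccccc5)c4)[C@H]3O)c2[o+]c1-c1cc(OCc2ccccc2)c(OCc2ccccc2)c(OCc2ccccc2)c1)c1cc(OCc2ccccc2)c(OCc2ccccc2)c(OCc2ccccc2)c1.[Cl-]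
F3 | step 12 | lower-unit (2S,3S) diastereomer of 21, robinetinidol-(4β→8)-ent-epigallocatechin 3-O-gallate | O=C(O[C@H]1Cc2c(O)cc(O)c([C@H]3c4ccc(O)cc4O[C@H](c4cc(O)c(O)c(O)c4)[C@H]3O)c2O[C@H]1c1cc(O)c(O)c(O)c1)c1cc(O)c(O)c(O)c1
F4 | step 9 | 5,7-bis(benzyloxy)-8-{(2R,3S,4R)-7-benzyloxy-3-hydroxy-2-[3,4,5-tris(benzyloxy)phenyl]chroman-4-yl}-2-phenyl-4H-1,3,2-benzodioxaborin | c1ccccc1B1OCc2c(OCc3ccccc3)cc(OCc3ccccc3)c([C@H]3c4ccc(OCc5ccccc5)cc4O[C@H](c4cc(OCc5ccccc5)c(OCc5ccccc5)c(OCc5ccccc5)c4)[C@H]3O)c2O1
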